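**Retrosynthetic overview** (cyclohexanone numbering: C1 C=O, C2 propenyl, C4 furanone, C5 hexenoyl)
1. Target ⇐ O-methyl tetronate diketone (chloride demethylation last) ⇐ diol ⇐ tetronate annulation: Felkin–Anh addition of a β-lithio-β-methoxymethacrylate to a methyl ketone on C4.
2. Methyl ketone and side-chain carbinol ⇐ two cis-fused γ-lactones used in turn as temporary rings ⇐ ozonolysis of the etheno bridge of a bicyclo[3.2.1]oct-6-ene; one bridge carbon becomes the first propenyl carbon, the other the quaternary furanone carbon.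
3. Bicyclo[3.2.1]octa-2,6-diene ⇐ cyclopentadiene + a 4-silyloxy vinyldiazoacetate by enantioselective cyclopropanation/Cope rearrangement (formal [4+3]); this makes the C1–C2 and C4–C5 bonds of the cyclohexanone in one operation.
4. Enabling feature: C2, C3 (the CH2) and C4, together with the two exocyclic carbons they carry cis (propenyl C-1 on C2, furanone C-5 on C4), are the five carbons of a cyclopentadiene ring; C5–C6–C1 is a three-carbon unit with an acyl-level carbon on C5 and oxygen on C1, i.e. a vinylcarbenoid.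
5. Ring order: cyclopropane (transient) → bicyclo[3.2.1] skeleton holding the six-membered carbocycle → γ-lactone A → γ-lactone B → furanone (tetronate) last.

Key step: step 3

Assumption: Rh2(R-DOSP)4 is taken to give bicycle 7 in the absolute configuration drawn; if the induction proves opposite, the mirror-image catalyst Rh2(S-DOSP)4 is used and nothing else changes.
Remark: the silyloxy-bearing ring carbon (step 3) and the side-chain carbinol carbon (step 8) both become ketones in step 15, so their configuration is inconsequential; the former is drawn endo as expected, the latter is carried as a mixture of epimers.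

**Step 1**
Reactants: 1 ethyl diazoacetate; 2 (tert-butyldimethylsilyloxy)acetaldehyde
Product: 3 ethyl 4-[(tert-butyldimethylsilyl)oxy]-2-diazo-3-hydroxybutanoate (racemic)
Conditions: DBU (10 mol%), MeCN, 0 °C → rt
Reagents that add atoms: none
Why: base-catalysed aldol-type addition of the nucleophilic diazo carbon to the aldehyde should give the β-hydroxy-α-diazo ester, whose carbinol centre is destroyed in step 2.

**Step 2**
Reactants: 3 ethyl 4-[(tert-butyldimethylsilyl)oxy]-2-diazo-3-hydroxybutanoate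
Product: 4 ethyl (3E)-4-[(tert-butyldimethylsilyl)oxy]-2-diazobut-3-enoate
Conditions: POCl3, Et3N, CH2Cl2, 0 °C; used at once
Reagents that add atoms: none
Why: dehydration of a β-hydroxy-α-diazo ester through its dichlorophosphate (E2) is the standard entry to vinyldiazoacetates and should give the conjugated (E)-enol ether, the only β-hydrogens being on the silyloxymethyl carbon.

**Step 3**
Reactants: 4 ethyl (3E)-4-[(tert-butyldimethylsilyl)oxy]-2-diazobut-3-enoate; 5 cyclopenta-1,3-diene (freshly cracked from commercial dicyclopentadiene)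
Product: 7 ethyl (1R,4R,5S)-4-[(tert-butyldimethylsilyl)oxy]bicyclo[3.2.1]octa-2,6-diene-2-carboxylate (4-endo silyl ether), via divinylcyclopropane 6 (not isolated)
Conditions: Rh2(R-DOSP)4 (1 mol%), 5 (5 equiv), pentane, −78 °C, slow addition of 4, then rt (40 °C if the Cope stage is incomplete)
Reagents that add atoms: none
Why: The dirhodium tetracarboxylate converts 4 with loss of N2 into a donor/acceptor vinylcarbenoid that cyclopropanates one double bond of cyclopentadiene (asynchronous [2+1], vinyl group cis to the ring) to give cis-1,2-divinylcyclopropane 6, which undergoes a [3,3] Cope shift through a boat transition state; the carbenoid carbon ends bonded to one diene terminus and the vinyl terminus to the other, so the C4–C5 and C1–C2 bonds of the future cyclohexanone form in one operation (formal [4+3]). The closest known reaction type is the tandem cyclopropanation/Cope rearrangement of vinyldiazoacetates with cyclopentadiene under chiral dirhodium tetracarboxylate catalysis. The three-membered ring closes by [2+1] cycloaddition and the bicyclo[3.2.1]octadiene, which contains the target's six-membered ring as three-carbon bridge, bridgeheads and methano bridge, by the [3,3]-sigmatropic shift. The two bridgehead stereocentres (C2 and C4 of the target, necessarily cis) are set in absolute terms by the chiral catalyst in the cyclopropanation, and the silyloxy-bearing carbon by the boat geometry, which places the (E)-substituent endo. The step needs carbenoid rather than vinylogous reactivity, and cyclopropanation faster than carbene dimerisation or pyrazole formation; the trans substituent on the vinyl terminus, the hydrocarbon solvent, excess diene and slow addition at low temperature are meant to secure this, and regiochemistry is not an issue because the diene is symmetric.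

**Step 4**
Reactants: 7 ethyl (1R,4R,5S)-4-[(tert-butyldimethylsilyl)oxy]bicyclo[3.2.1]octa-2,6-diene-2-carboxylate
Product: 8 ethyl 4-endo-[(tert-butyldimethylsilyl)oxy]bicyclo[3.2.1]oct-6-ene-2-endo-carboxylate
Conditions: Cu(OAc)2 (5 mol%), 1,2-bis(diphenylphosphino)benzene (5 mol%), (EtO)2MeSiH, t-BuOH, toluene, rt; then NaOEt (10 mol%), EtOH, rt
Reagents that add atoms: none
Why: copper hydride conjugate reduction takes the enoate and leaves the isolated strained alkene and the silyl ether, and both exo-face protonation of the ester enolate and ethoxide equilibration place the ester equatorial (endo), cis to the etheno bridge, which sets C5 of the target relative to C4.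

**Step 5**
Reactants: 8 ethyl 4-endo-[(tert-butyldimethylsilyl)oxy]bicyclo[3.2.1]oct-6-ene-2-endo-carboxylate
Product: 11 6-[(tert-butyldimethylsilyl)oxy]-5-(hydroxymethyl)hexahydro-2-benzofuran-1(3H)-one (cis-fused, 3a,5,6,7a-all-cis), via ozonide 9 (not isolated), via diol ester 10 (not isolated)
Conditions: O3, CH2Cl2/EtOH, −78 °C; NaBH4, −78 → 0 °C; AcOH; then PPTS (cat.), toluene, 50 °C
Reagents that add atoms: ozone, [O-][O+]=O
Why: ozonolysis with reductive work-up cuts the only C=C into two hydroxymethyl arms held cis by the former bridge, and only the arm next to the cis ester can close a five-membered ring, so acid-catalysed lactonisation differentiates the arms and locks the C4/C5 cis relation.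

**Step 6**
Reactants: 11 6-[(tert-butyldimethylsilyl)oxy]-5-(hydroxymethyl)hexahydro-2-benzofuran-1(3H)-one
Product: 12 6-[(tert-butyldimethylsilyl)oxy]-1-oxooctahydro-2-benzofuran-5-carbaldehyde (all-cis)
Conditions: Dess–Martin periodinane, NaHCO3, CH2Cl2, 0 °C → rt
Reagents that add atoms: none
Why: buffered Dess–Martin oxidation of the free primary alcohol should give the aldehyde without epimerising its α-centre or eliminating the β-silyloxy group.

**Step 7**
Reactants: 12 6-[(tert-butyldimethylsilyl)oxy]-1-oxooctahydro-2-benzofuran-5-carbaldehyde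
Product: 13 6-[(tert-butyldimethylsilyl)oxy]-5-[(1E)-prop-1-en-1-yl]hexahydro-2-benzofuran-1(3H)-one (all-cis)
Conditions: CrCl2 (8 equiv), CH3CHI2 (2 equiv), THF, rt
Reagents that add atoms: 1,1-diiodoethane, CC(I)I
Why: Takai–Utimoto ethylidenation with the geminal dichromium reagent is non-basic and E-selective for aldehydes, so the (E)-propenyl group should form without epimerising the adjacent centre (C2 of the target) and without touching the lactone.

**Step 8**
Reactants: 13 6-[(tert-butyldimethylsilyl)oxy]-5-[(1E)-prop-1-en-1-yl]hexahydro-2-benzofuran-1(3H)-one; 14 (2E)-5-bromopent-2-ene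
Product: 17 (4E)-1-{5-[(tert-butyldimethylsilyl)oxy]-2-(hydroxymethyl)-4-[(1E)-prop-1-en-1-yl]cyclohexyl}hex-4-en-1-ol (ring all-cis; both carbinol epimers), via Grignard reagent 15 (not isolated), via lactol 16 (not isolated)
Conditions: iBu2AlH (1.1 equiv), CH2Cl2, −78 °C; then 15 (from 14, Mg, THF; 3 equiv), −78 → 0 °C; aq. potassium sodium tartrate
Reagents that add atoms: none
Why: iBu2AlH at −78 °C stops at the aluminium lactolate, which the homoallylic Grignard reagent opens in the same flask (one-pot reduction/Grignard addition) to the 1,4-diol; the new carbinol centre is uncontrolled and is oxidised in step 15.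

**Step 9**
Reactants: 17 (4E)-1-{5-[(tert-butyldimethylsilyl)oxy]-2-(hydroxymethyl)-4-[(1E)-prop-1-en-1-yl]cyclohexyl}hex-4-en-1-ol
Product: 19 5-[(tert-butyldimethylsilyl)oxy]-3-[(3E)-pent-3-en-1-yl]-6-[(1E)-prop-1-en-1-yl]hexahydro-2-benzofuran-1(3H)-one (cis-fused, 3a,5,6,7a-all-cis), via lactol 18 (not isolated)
Conditions: TEMPO (20 mol%), PhI(OAc)2 (2.5 equiv), CH2Cl2, rt
Reagents that add atoms: none
Why: the oxoammonium oxidant takes the primary alcohol selectively, the aldehyde is captured by the cis secondary hydroxyl as a lactol and oxidised on to the γ-lactone (oxidative lactonisation of a 1,4-diol), which moves the lactone carbonyl onto the carbon destined to be the furanone C-5 and masks the side-chain carbinol.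

**Step 10**
Reactants: 19 5-[(tert-butyldimethylsilyl)oxy]-3-[(3E)-pent-3-en-1-yl]-6-[(1E)-prop-1-en-1-yl]hexahydro-2-benzofuran-1(3H)-one
Product: 20 1-{4-[(tert-butyldimethylsilyl)oxy]-2-[(4E)-1-hydroxyhex-4-en-1-yl]-5-[(1E)-prop-1-en-1-yl]cyclohexyl}ethan-1-one (in equilibrium with its cyclic hemiketal)
Conditions: MeLi (1.1 equiv), THF, −78 °C; AcOH, −78 °C
Reagents that add atoms: methyllithium, [Li]C
Why: one equivalent of MeLi adds to the γ-lactone at −78 °C and stops at the lithium lactolate, which a cold quench releases as the methyl ketone.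

**Step 11**
Reactants: 20 1-{4-[(tert-butyldimethylsilyl)oxy]-2-[(4E)-1-hydroxyhex-4-en-1-yl]-5-[(1E)-prop-1-en-1-yl]cyclohexyl}ethan-1-one
Product: 21 1-{4-[(tert-butyldimethylsilyl)oxy]-2-[(4E)-1-[(tert-butyldimethylsilyl)oxy]hex-4-en-1-yl]-5-[(1E)-prop-1-en-1-yl]cyclohexyl}ethan-1-one
Conditions: TBSCl, imidazole, DMAP (cat.), DMF, rt → 40 °C
Reagents that add atoms: tert-butyldimethylsilyl chloride, CC(C)(C)[Si](C)(C)Cl
Why: silylation of the secondary hydroxyl of the open hydroxy-ketone form (the tertiary hemiketal hydroxyl does not react) drains the ring–chain equilibrium and removes a chelating hydroxyl before the stereo-determining addition.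

**Step 12**
Reactants: 22 methyl propanoate; 23 methyl formate
Product: 25 methyl (2E)-3-methoxy-2-methylprop-2-enoate, via sodium enolate 24 (not isolated)
Conditions: NaH, THF, 0 °C → rt; then Me2SO4, DMF, rt
Reagents that add atoms: dimethyl sulfate, COS(=O)(=O)OC
Why: crossed Claisen formylation of the propanoate followed by O-methylation of the sodium enolate should give the β-methoxymethacrylate in its more stable (E) geometry.

**Step 13**
Reactants: 21 1-{4-[(tert-butyldimethylsilyl)oxy]-2-[(4E)-1-[(tert-butyldimethylsilyl)oxy]hex-4-en-1-yl]-5-[(1E)-prop-1-en-1-yl]cyclohexyl}ethan-1-one; 25 methyl (2E)-3-methoxy-2-methylprop-2-enoate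
Product: 28 (5R)-5-{4-[(tert-butyldimethylsilyl)oxy]-2-[(4E)-1-[(tert-butyldimethylsilyl)oxy]hex-4-en-1-yl]-5-[(1E)-prop-1-en-1-yl]cyclohexyl}-4-methoxy-3,5-dimethylfuran-2(5H)-one, via lithioacrylate 26 (not isolated), via hydroxy ester 27 (not isolated)
Conditions: LiN(iPr)2, THF, −90 °C (25 → 26); then 21, −90 → −20 °C; aq. NH4Cl
Reagents that add atoms: none
Why: the β-lithio-β-methoxyacrylate (lithium chelated by the ester) adds to the methyl ketone and the tertiary alkoxide, held cis to the ester, lactonises to the 4-methoxyfuran-2(5H)-one; Felkin–Anh attack anti to the ring bond leading to the silyloxyalkyl-bearing carbon, past the ring hydrogen, should give the (R) quaternary centre.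

**Step 14**
Reactants: 28 the bis(silyl ether) methyl tetronate
Product: 29 (5R)-5-{4-hydroxy-2-[(4E)-1-hydroxyhex-4-en-1-yl]-5-[(1E)-prop-1-en-1-yl]cyclohexyl}-4-methoxy-3,5-dimethylfuran-2(5H)-one
Conditions: HF·pyridine, pyridine, THF, 0 °C → rt
Reagents that add atoms: none
Why: buffered fluoride cleaves both secondary silyl ethers and should leave the methyl tetronate and the two alkenes untouched.

**Step 15**
Reactants: 29 the diol methyl tetronate
Product: 30 (2S,4S,5R)-5-[(4E)-hex-4-enoyl]-4-[(2R)-3-methoxy-2,4-dimethyl-5-oxo-2,5-dihydrofuran-2-yl]-2-[(1E)-prop-1-en-1-yl]cyclohexan-1-one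
Conditions: Dess–Martin periodinane (3 equiv), NaHCO3, CH2Cl2, 0 °C → rt
Reagents that add atoms: none
Why: buffered, non-basic Dess–Martin oxidation of both secondary alcohols should give the 1,4-diketone without epimerising C2 or C5, and the carbinol epimers converge to one ketone.

**Step 16**
Reactants: 30 the O-methyl ether of the target
Product: 31 (2S,4S,5R)-5-[(4E)-hex-4-enoyl]-4-[(2R)-3-hydroxy-2,4-dimethyl-5-oxo-2,5-dihydrofuran-2-yl]-2-[(1E)-prop-1-en-1-yl]cyclohexan-1-one (target)
Conditions: LiCl, DMSO, 50 °C; then dilute HCl to pH 3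
Reagents that add atoms: none
Why: chloride attacks the O-methyl group of the vinylogous ester (SN2 demethylation of a methyl tetronate) under essentially neutral conditions that should neither epimerise the ketone α-centres nor move the β,γ-double bond into conjugation.

**Compound list**
1 | ethyl diazoacetate | CCOC(=O)C=[N+]=[N-] | starting material
2 | (tert-butyldimethylsilyloxy)acetaldehyde | CC(C)(C)[Si](C)(C)OCC=O | starting material
3 | ethyl 4-[(tert-butyldimethylsilyl)oxy]-2-diazo-3-hydroxybutanoate (racemic) | CCOC(=O)C(=[N+]=[N-])C(O)CO[Si](C)(C)C(C)(C)C | intermediate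
4 | ethyl (3E)-4-[(tert-butyldimethylsilyl)oxy]-2-diazobut-3-enoate | CCOC(=O)C(=[N+]=[N-])/C=C/O[Si](C)(C)C(C)(C)C | intermediate
5 | cyclopenta-1,3-diene | C1=CC=CC1 | starting material
6 | ethyl 6-[(E)-2-(tert-butyldimethylsilyloxy)ethenyl]bicyclo[3.1.0]hex-2-ene-6-carboxylate (ethenyl group cis to the five-membered ring) | CCOC(=O)[C@@]1(/C=C/O[Si](C)(C)C(C)(C)C)[C@@H]2CC=C[C@H]12 | intermediate
7 | ethyl (1R,4R,5S)-4-[(tert-butyldimethylsilyl)oxy]bicyclo[3.2.1]octa-2,6-diene-2-carboxylate | CCOC(=O)C1=C[C@H](O[Si](C)(C)C(C)(C)C)[C@H]2C[C@@H]1C=C2 | intermediate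
8 | ethyl 4-endo-[(tert-butyldimethylsilyl)oxy]bicyclo[3.2.1]oct-6-ene-2-endo-carboxylate | CCOC(=O)[C@@H]1C[C@H](O[Si](C)(C)C(C)(C)C)[C@H]2C[C@@H]1C=C2 | intermediate
9 | ozonide of 8 (1,2,4-trioxolane across the former etheno bridge; acetal carbons unassigned) | CCOC(=O)[C@@H]1C[C@H](O[Si](C)(C)C(C)(C)C)[C@H]2C[C@@H]1C1OC2OO1 | intermediate
10 | ethyl 5-[(tert-butyldimethylsilyl)oxy]-2,4-bis(hydroxymethyl)cyclohexane-1-carboxylate (all-cis) | CCOC(=O)[C@@H]1C[C@H](O[Si](C)(C)C(C)(C)C)[C@H](CO)C[C@@H]1CO | intermediate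
11 | 6-[(tert-butyldimethylsilyl)oxy]-5-(hydroxymethyl)hexahydro-2-benzofuran-1(3H)-one (all-cis) | O=C1[C@@H]2C[C@H](O[Si](C)(C)C(C)(C)C)[C@H](CO)C[C@@H]2CO1 | intermediate
12 | 6-[(tert-butyldimethylsilyl)oxy]-1-oxooctahydro-2-benzofuran-5-carbaldehyde (all-cis) | O=C1[C@@H]2C[C@H](O[Si](C)(C)C(C)(C)C)[C@H](C=O)C[C@@H]2CO1 | intermediate
13 | 6-[(tert-butyldimethylsilyl)oxy]-5-[(1E)-prop-1-en-1-yl]hexahydro-2-benzofuran-1(3H)-one (all-cis) | O=C1[C@@H]2C[C@H](O[Si](C)(C)C(C)(C)C)[C@H](/C=C/C)C[C@@H]2CO1 | intermediate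
14 | (2E)-5-bromopent-2-ene | C/C=C/CCBr | starting material
15 | [(3E)-pent-3-en-1-yl]magnesium bromide | C/C=C/CC[Mg]Br | intermediate
16 | 6-[(tert-butyldimethylsilyl)oxy]-5-[(1E)-prop-1-en-1-yl]octahydro-2-benzofuran-1-ol (lactol, present as its aluminium alkoxide) | OC1[C@@H]2C[C@H](O[Si](C)(C)C(C)(C)C)[C@H](/C=C/C)C[C@@H]2CO1 | intermediate
17 | (4E)-1-{5-[(tert-butyldimethylsilyl)oxy]-2-(hydroxymethyl)-4-[(1E)-prop-1-en-1-yl]cyclohexyl}hex-4-en-1-ol (ring all-cis; carbinol epimers) | C/C=C/CCC(O)[C@@H]1C[C@H](O[Si](C)(C)C(C)(C)C)[C@H](/C=C/C)C[C@@H]1CO | intermediate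
18 | 5-[(tert-butyldimethylsilyl)oxy]-3-[(3E)-pent-3-en-1-yl]-6-[(1E)-prop-1-en-1-yl]octahydro-2-benzofuran-1-ol (lactol) | C/C=C/CCC1[C@@H]2C[C@H](O[Si](C)(C)C(C)(C)C)[C@H](/C=C/C)C[C@@H]2C(O)O1 | intermediate
19 | 5-[(tert-butyldimethylsilyl)oxy]-3-[(3E)-pent-3-en-1-yl]-6-[(1E)-prop-1-en-1-yl]hexahydro-2-benzofuran-1(3H)-one | C/C=C/CCC1[C@@H]2C[C@H](O[Si](C)(C)C(C)(C)C)[C@H](/C=C/C)C[C@@H]2C(=O)O1 | intermediate
20 | 1-{4-[(tert-butyldimethylsilyl)oxy]-2-[(4E)-1-hydroxyhex-4-en-1-yl]-5-[(1E)-prop-1-en-1-yl]cyclohexyl}ethan-1-one (ring all-cis) | C/C=C/CCC(O)[C@@H]1C[C@H](O[Si](C)(C)C(C)(C)C)[C@H](/C=C/C)C[C@@H]1C(C)=O | intermediate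
21 | 1-{4-[(tert-butyldimethylsilyl)oxy]-2-[(4E)-1-[(tert-butyldimethylsilyl)oxy]hex-4-en-1-yl]-5-[(1E)-prop-1-en-1-yl]cyclohexyl}ethan-1-one | C/C=C/CCC(O[Si](C)(C)C(C)(C)C)[C@@H]1C[C@H](O[Si](C)(C)C(C)(C)C)[C@H](/C=C/C)C[C@@H]1C(C)=O | intermediate
22 | methyl propanoate | CCC(=O)OC | starting material
23 | methyl formate | COC=O | starting material
24 | sodium enolate of methyl 2-methyl-3-oxopropanoate | [Na+].[O-]C=C(C)C(=O)OC | intermediate
25 | methyl (2E)-3-methoxy-2-methylprop-2-enoate | CO/C=C(\C)C(=O)OC | intermediate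
26 | methyl (2E)-3-lithio-3-methoxy-2-methylprop-2-enoate (lithium cis to the ester) | [Li]/C(OC)=C(/C)C(=O)OC | intermediate
27 | methyl (2E,4R)-4-hydroxy-3-methoxy-2-methyl-4-(cyclohexyl of 21)pent-2-enoate (as its lithium alkoxide) | C/C=C/CCC(O[Si](C)(C)C(C)(C)C)[C@@H]1C[C@H](O[Si](C)(C)C(C)(C)C)[C@H](/C=C/C)C[C@@H]1[C@@](C)(O)/C(OC)=C(/C)C(=O)OC | intermediate
28 | (5R)-5-{4-[(tert-butyldimethylsilyl)oxy]-2-[(4E)-1-[(tert-butyldimethylsilyl)oxy]hex-4-en-1-yl]-5-[(1E)-prop-1-en-1-yl]cyclohexyl}-4-methoxy-3,5-dimethylfuran-2(5H)-one | C/C=C/CCC(O[Si](C)(C)C(C)(C)C)[C@@H]1C[C@H](O[Si](C)(C)C(C)(C)C)[C@H](/C=C/C)C[C@@H]1[C@@]1(C)OC(=O)C(C)=C1OC | intermediate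
29 | (5R)-5-{4-hydroxy-2-[(4E)-1-hydroxyhex-4-en-1-yl]-5-[(1E)-prop-1-en-1-yl]cyclohexyl}-4-methoxy-3,5-dimethylfuran-2(5H)-one | C/C=C/CCC(O)[C@@H]1C[C@H](O)[C@H](/C=C/C)C[C@@H]1[C@@]1(C)OC(=O)C(C)=C1OC | intermediate
30 | (2S,4S,5R)-5-[(4E)-hex-4-enoyl]-4-[(2R)-3-methoxy-2,4-dimethyl-5-oxo-2,5-dihydrofuran-2-yl]-2-[(1E)-prop-1-en-1-yl]cyclohexan-1-one | C/C=C/CCC(=O)[C@@H]1CC(=O)[C@H](/C=C/C)C[C@@H]1[C@@]1(C)OC(=O)C(C)=C1OC | intermediate
31 | (2S,4S,5R)-5-[(4E)-hex-4-enoyl]-4-[(2R)-3-hydroxy-2,4-dimethyl-5-oxo-2,5-dihydrofuran-2-yl]-2-[(1E)-prop-1-en-1-yl]cyclohexan-1-one | C/C=C/CCC(=O)[C@@H]1CC(=O)[C@H](/C=C/C)C[C@@H]1[C@@]1(C)OC(=O)C(C)=C1O | target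

**Step count**
Total: 16 steps. Longest linear sequence: 15 steps (steps 1–11 and 13–16; step 12 is a one-step side branch).

**Steps most likely to fail**

Step 3. The donor-substituted vinyl diazo ester may be lost by electrocyclisation to a pyrazole, by carbene dimerisation or by attack at the vinyl terminus, or the Cope stage and the enantioselection may suffer from the silyloxy group. The fallback introduces the ring oxygen after the annulation and sets out from 5. Commercial ethyl acetoacetate is converted by diazo transfer (p-acetamidobenzenesulfonyl azide, Et3N) into ethyl 2-diazo-3-oxobutanoate F1. NaBH4 reduction gives ethyl 2-diazo-3-hydroxybutanoate F2, and POCl3/Et3N dehydration gives ethyl 2-diazobut-3-enoate F3. The same Rh2(R-DOSP)4-catalysed cyclopropanation/Cope reaction with 5 should then give ethyl bicyclo[3.2.1]octa-2,6-diene-2-carboxylate F4. Allylic oxidation of its only non-bridgehead allylic CH2 (Rh2(cap)4, t-BuOOH) gives ethyl 4-oxobicyclo[3.2.1]octa-2,6-diene-2-carboxylate F5. Luche reduction (NaBH4, CeCl3) from the exo face gives ethyl 4-endo-hydroxybicyclo[3.2.1]octa-2,6-diene-2-carboxylate F6, and silylation (TBSCl, imidazole) comes back to the route at 7.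

Step 13. Facial selectivity in the addition to the methyl ketone may be poor or reversed, or the vinyllithium may enolise the ketone instead of adding.

Step 16. The warm demethylation may epimerise C5 or C2, move the β,γ-double bond into conjugation, or trigger aldol closure of the 1,4-diketone. The fallback changes the tetronate protecting group before the ketones exist; it sets out from 28. LiCl/DMSO demethylation at this stage gives the bis(silyl ether) tetronic acid F7. Mitsunobu O-alkylation (allyl alcohol, PPh3, diisopropyl azodicarboxylate) gives the allyl tetronate F8, HF·pyridine gives the allyl tetronate diol F9, and Dess–Martin oxidation gives the allyl tetronate diketone F10. Deallylation with Pd(PPh3)4 and morpholine at room temperature comes back to the route at 31.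

**Further compounds**
F1 | step 3 | ethyl 2-diazo-3-oxobutanoate | CCOC(=O)C(=[N+]=[N-])C(C)=O
F2 | step 3 | ethyl 2-diazo-3-hydroxybutanoate (racemic) | CCOC(=O)C(=[N+]=[N-])C(C)O
F3 | step 3 | ethyl 2-diazobut-3-enoate | CCOC(=O)C(=[N+]=[N-])C=C
F4 | step 3 | ethyl bicyclo[3.2.1]octa-2,6-diene-2-carboxylate (same enantiomeric series as 7) | CCOC(=O)C1=CC[C@H]2C[C@@H]1C=C2
F5 | step 3 | ethyl 4-oxobicyclo[3.2.1]octa-2,6-diene-2-carboxylate | CCOC(=O)C1=CC(=O)[C@H]2C[C@@H]1C=C2
F6 | step 3 | ethyl 4-endo-hydroxybicyclo[3.2.1]octa-2,6-diene-2-carboxylate | CCOC(=O)C1=C[C@H](O)[C@H]2C[C@@H]1C=C2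
F7 | step 16 | (5R)-5-{4-[(tert-butyldimethylsilyl)oxy]-2-[(4E)-1-[(tert-butyldimethylsilyl)oxy]hex-4-en-1-yl]-5-[(1E)-prop-1-en-1-yl]cyclohexyl}-4-hydroxy-3,5-dimethylfuran-2(5H)-one | C/C=C/CCC(O[Si](C)(C)C(C)(C)C)[C@@H]1C[C@H](O[Si](C)(C)C(C)(C)C)[C@H](/C=C/C)C[C@@H]1[C@@]1(C)OC(=O)C(C)=C1O
F8 | step 16 | 4-(allyloxy) analogue of 28 | C/C=C/CCC(O[Si](C)(C)C(C)(C)C)[C@@H]1C[C@H](O[Si](C)(C)C(C)(C)C)[C@H](/C=C/C)C[C@@H]1[C@@]1(C)OC(=O)C(C)=C1OCC=C
F9 | step 16 | 4-(allyloxy) analogue of 29 | C/C=C/CCC(O)[C@@H]1C[C@H](O)[C@H](/C=C/C)C[C@@H]1[C@@]1(C)OC(=O)C(C)=C1OCC=C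
F10 | step 16 | 4-(allyloxy) analogue of 30 | C/C=C/CCC(=O)[C@@H]1CC(=O)[C@H](/C=C/C)C[C@@H]1[C@@]1(C)OC(=O)C(C)=C1OCC=C
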